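Begin from the amounts in the red flask, which is also the flask asked about, followed so far.

| flask | solid substrate | enzyme | remark | time |
|---|---|---|---|---|
| red | 0.050 M | 2.4 µM | the very flask that is asked about, followed so far |  |
| flask | 0.050 M | 2.4 µM |  | 4.0 min |

red run (percent of the solid substrate charged)

| time / s | target / % | starting material / % | solid substrate / % |
|---|---|---|---|
| 10.0 | 1.5 | 0.2 | 98.7 |
| 25.0 | 3.0 | 0.1 | 98.4 |
| 50.0 | 4.1 | 0 | 95.3 |
| 80.0 | 6.3 | 0 | 92.9 |

(scatter of a reading: 0.5 percentage points)

* amount of target at 4.0 min, in percent of the solid substrate charged
* concentration of starting material in solution at 4.0 min, in percent of saturation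

- solid substrate is a solid; its amount is given per volume of the solution
- at the start none of the solid substrate is in solution
- starting material is what solid substrate becomes in solution
- starting material means what is dissolved; the solid is not counted in it

At 80.0 s the red flask has lost 7.10% of its charge from the solid substrate, yet c(starting material) reads 0%, so what dissolves is used as it arrives, and I take the passage out of the solid as the rate-limiting step. Your quantity is then the supply, read from this scattered loss as 0.0532 min⁻¹, the share of the charge leaving the solid per unit time.

Does this loss arrive as target? Target reads 6.3%, a gap of 0.8 percentage points against a scatter of 0.5 points per reading, so this gap does not tell you whether something else forms. Carried to 4.0 min, my reckoning gives a loss of 21.3%, and I expect target somewhat below that, with c(starting material) small against saturation, though no solubility was measured.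

The forecast gives 18% of target and 30% of saturation, on this ground: “The process is therefore steady”.

The flask gives 12.8% of target and 0% of saturation.

    target ⇌ isomer of the product (K = 1.40, k = 0.0100 s⁻¹)
    solid substrate ⇌ starting material, rate k2*(cs2 - [starting material]) while solid is left; crystals form when [starting material] > cs2 (solubility = 24.0 mM, k = 0.00200 s⁻¹)
    starting material + enzyme → target + enzyme, rate k3*[starting material]*[enzyme]/(1 + ([starting material]/Km3) + ([starting material]/Ksi3)^2) (0.130 M, 4.00 mM, k = 8.90 × 10⁷ M⁻¹ s⁻¹)

At 4.0 min the flask holds 77.0% of solid substrate, a loss of 23.0% against the 21.3% reckoned from the supply, and that loss stands as 12.8% of target beside 10.2% of isomer of the product. The neighbour flask, read at 15 min, is reckoned the same way: the supply gives a loss of 79.8%, and with 14% of solid substrate left that flask holds 39.3% of target and 47.1% of isomer of the product, 86.4% together.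

(The runs are calculated for substances that don't exist; scatter was added.)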